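**Retrosynthetic overview**
- The strategy rests on ring B: the ketone-bearing C1' sits between C2'–OH and C6'–OMe, with C4'–Me para. This is the pattern left when a carboxylate adds across the triple bond of 3-methoxy-5-methylbenzyne and its acyl group then moves from O to C.
- Target 22 comes from benzyl ether 21 by hydrogenolysis of the ring-A C3–OBn; 21 comes from acid 10 and silyl triflate 18, cutting C2'–O and C1'–C(=O) in one aryne σ-insertion.
- Acid 10 comes from methyl 5-methoxysalicylate 1 by two phenol-directed ortho-formylations: the first CHO (C3) becomes OH by Baeyer–Villiger oxidation, the second (C4) becomes CO2H by Pinnick oxidation.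
- Silyl triflate 18 comes from 3-methoxy-5-methylphenol 11 by carbamate-directed ortho-silylation at C2 and exchange of the carbamate for a triflate.
- No ring is formed: both benzene rings are bought, and the route only decorates and joins them.

Key step: step 10

Remark: the target has no stereocentre and its SMILES carries no stereodescriptor, so it is treated as achiral and no enantiocontrol is planned.

**Route**

Step 1
Reactants: 1 methyl 2-hydroxy-5-methoxybenzoate (methyl 5-methoxysalicylate)
Product: 3 methyl 3-formyl-2-hydroxy-5-methoxybenzoate, via hydroxymethyl phenol 2 (not isolated)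
Conditions: MgCl2, Et3N, (CH2O)n, MeCN, reflux; aq. HCl work-up
Reagents that add atoms: paraformaldehyde (formaldehyde unit), C=O
Why: Magnesium-mediated ortho-formylation (Casnati–Skattebøl reaction): the magnesium phenoxide should deliver formaldehyde only to C3, the one free position ortho to the OH, and a second formaldehyde oxidises the hydroxymethyl phenol 2 to the aldehyde by hydride transfer.

Step 2
Reactants: 3 methyl 3-formyl-2-hydroxy-5-methoxybenzoate
Product: 4 methyl 3-formyl-2,5-dimethoxybenzoate
Conditions: MeI, K2CO3, DMF, 50 °C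
Reagents that add atoms: iodomethane, CI
Why: Williamson O-methylation of the phenoxide, to which the aldehyde and the methyl ester are inert.

Step 3
Reactants: 4 methyl 3-formyl-2,5-dimethoxybenzoate
Product: 6 methyl 3-hydroxy-2,5-dimethoxybenzoate, via aryl formate 5 (not isolated)
Conditions: mCPBA, CH2Cl2, 0 °C to rt; aq. NaHCO3 wash; then K2CO3 (cat.), MeOH, rt
Reagents that add atoms: mCPBA, OOC(=O)c1cccc(Cl)c1
Why: Baeyer–Villiger oxidation of an ortho-alkoxybenzaldehyde, in which the aryl group and not hydride should migrate in the Criegee adduct because of the ortho methoxy group, followed by methanolysis of the aryl formate 5, which leaves the methyl benzoate untouched.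

Step 4
Reactants: 6 methyl 3-hydroxy-2,5-dimethoxybenzoate
Product: 8 methyl 4-formyl-3-hydroxy-2,5-dimethoxybenzoate, via hydroxymethyl phenol 7 (not isolated)
Conditions: MgCl2, Et3N, (CH2O)n, MeCN, reflux; aq. HCl work-up
Reagents that add atoms: paraformaldehyde (formaldehyde unit), C=O
Why: Magnesium-mediated ortho-formylation (Casnati–Skattebøl reaction) again, now unambiguous because C2 carries OMe and C4 is the only free position ortho to the C3–OH, so the carbon that becomes the ketone is placed between the two oxygens.

Step 5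
Reactants: 8 methyl 4-formyl-3-hydroxy-2,5-dimethoxybenzoate
Product: 9 methyl 3-(benzyloxy)-4-formyl-2,5-dimethoxybenzoate
Conditions: BnBr, K2CO3, DMF, 60 °C
Reagents that add atoms: benzyl bromide, BrCc1ccccc1
Why: Williamson etherification of the chelated phenol, which masks the only other acidic or nucleophilic OH before the aryne step.

Step 6
Reactants: 9 methyl 3-(benzyloxy)-4-formyl-2,5-dimethoxybenzoate
Product: 10 2-(benzyloxy)-3,6-dimethoxy-4-(methoxycarbonyl)benzoic acid
Conditions: NaClO2, NaH2PO4, 2-methyl-2-butene, t-BuOH/H2O, rt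
Reagents that add atoms: sodium chlorite, [Na+].[O-]Cl=O
Why: Pinnick oxidation, which tolerates hindered di-ortho-substituted aldehydes, with the alkene scavenger keeping hypochlorous acid away from the electron-rich ring; the ester and the benzyl ether are not affected.

Step 7
Reactants: 11 3-methoxy-5-methylphenol
Product: 12 3-methoxy-5-methylphenyl N-isopropylcarbamate
Conditions: i-PrNCO, Et3N (cat.), CH2Cl2, rt
Reagents that add atoms: isopropyl isocyanate, CC(C)N=C=O
Why: Base-catalysed addition of the phenol to the isocyanate (carbamoylation), which installs a directing group that can later be removed under mild base.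

Step 8
Reactants: 12 3-methoxy-5-methylphenyl N-isopropylcarbamate
Product: 16 3-methoxy-5-methyl-2-(trimethylsilyl)phenyl N-isopropylcarbamate, via N-TBS carbamate 13 (not isolated), via 2-lithio N-TBS carbamate 14 (not isolated), via N-TBS 2-TMS carbamate 15 (not isolated)
Conditions: TBSOTf, TMEDA, Et2O, 0 °C to rt; then n-BuLi, TMEDA, −78 °C; TMSCl, −78 °C to rt; aq. NaHSO4 work-up
Reagents that add atoms: chlorotrimethylsilane, C[Si](C)(C)Cl
Why: Directed ortho-metalation: after in situ N-silylation of the carbamate N–H, n-BuLi/TMEDA should lithiate C2, the only carbon flanked by both the carbamate and the methoxy group, TMSCl quenches the aryllithium at −78 °C before an anionic Fries shift can occur, and the N-silyl group is lost on acidic work-up.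

Step 9
Reactants: 16 3-methoxy-5-methyl-2-(trimethylsilyl)phenyl N-isopropylcarbamate
Product: 18 3-methoxy-5-methyl-2-(trimethylsilyl)phenyl trifluoromethanesulfonate, via silyl phenol 17 (not isolated)
Conditions: DBU, Et2NH, MeCN, 40 °C; then PhNTf2, rt
Reagents that add atoms: N-phenylbis(trifluoromethanesulfonimide), O=S(=O)(N(c1ccccc1)S(=O)(=O)C(F)(F)F)C(F)(F)F
Why: E1cB cleavage of the N-monoalkyl carbamate (DBU removes the N–H, the phenoxide leaves, Et2NH traps the isopropyl isocyanate as a urea) followed by O-triflation of the phenoxide in the same flask, under conditions that leave the aryl–silicon bond intact.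

Step 10
Reactants: 10 2-(benzyloxy)-3,6-dimethoxy-4-(methoxycarbonyl)benzoic acid; 18 3-methoxy-5-methyl-2-(trimethylsilyl)phenyl trifluoromethanesulfonate
Product: 21 methyl 3-(benzyloxy)-4-(2-hydroxy-6-methoxy-4-methylbenzoyl)-2,5-dimethoxybenzoate, via aryne 19 (not isolated), via aryl carbanion 20 (not isolated)
Conditions: 18 (1.5 equiv), CsF (4 equiv), THF (dilute), 125 °C, sealed tube; aq. NH4Cl work-up
Reagents that add atoms: none
Why: Fluoride removes the silyl group of 18 and triflate leaves, giving aryne 19; the caesium carboxylate of 10 adds through oxygen to the aryne carbon remote from the methoxy group, so the negative charge appears on the carbon next to OMe (carbanion 20). This carbanion attacks the ester carbonyl two atoms away through a four-membered transition state, and the strained alkoxide opens by C–O cleavage to the diaryl ketone and the ring-B phenoxide, which is protonated on work-up. The closest known reaction type is the fluoride-mediated insertion of arynes into the O–C(acyl) bond of carboxylic acids, which gives ortho-hydroxyaryl ketones in hot THF. No ring is closed (the four-membered cycle is only passed through) and no stereocentre is formed. The step needs O-attack at the distal aryne carbon, which the inductive and distortion effect of the 3-methoxy group should secure, and it sets the OH/OMe differentiation of ring B and the tetra-ortho-substituted ketone together. It also needs acyl transfer to outrun protonation of 20, which is helped by the aprotic medium, high dilution and high temperature, and by 10 having no acidic proton other than the carboxyl one.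

Step 11
Reactants: 21 methyl 3-(benzyloxy)-4-(2-hydroxy-6-methoxy-4-methylbenzoyl)-2,5-dimethoxybenzoate
Product: 22 pseudocercone A (methyl 3-hydroxy-4-(2-hydroxy-6-methoxy-4-methylbenzoyl)-2,5-dimethoxybenzoate)
Conditions: H2 (1 atm), 10% Pd/C, EtOAc, rt
Reagents that add atoms: none
Why: Hydrogenolysis of the benzyl aryl ether, under which the hindered, hydrogen-bonded diaryl ketone, the aryl methyl ethers and the methyl ester should stay intact.

**Compound list**
1 | methyl 2-hydroxy-5-methoxybenzoate | COC(=O)c1cc(OC)ccc1O | starting material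
2 | methyl 2-hydroxy-3-(hydroxymethyl)-5-methoxybenzoate | COC(=O)c1cc(OC)cc(CO)c1O | intermediate
3 | methyl 3-formyl-2-hydroxy-5-methoxybenzoate | COC(=O)c1cc(OC)cc(C=O)c1O | intermediate
4 | methyl 3-formyl-2,5-dimethoxybenzoate | COC(=O)c1cc(OC)cc(C=O)c1OC | intermediate
5 | methyl 3-(formyloxy)-2,5-dimethoxybenzoate | COC(=O)c1cc(OC)cc(OC=O)c1OC | intermediate
6 | methyl 3-hydroxy-2,5-dimethoxybenzoate | COC(=O)c1cc(OC)cc(O)c1OC | intermediate
7 | methyl 3-hydroxy-4-(hydroxymethyl)-2,5-dimethoxybenzoate | COC(=O)c1cc(OC)c(CO)c(O)c1OC | intermediate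
8 | methyl 4-formyl-3-hydroxy-2,5-dimethoxybenzoate | COC(=O)c1cc(OC)c(C=O)c(O)c1OC | intermediate
9 | methyl 3-(benzyloxy)-4-formyl-2,5-dimethoxybenzoate | COC(=O)c1cc(OC)c(C=O)c(OCc2ccccc2)c1OC | intermediate
10 | 2-(benzyloxy)-3,6-dimethoxy-4-(methoxycarbonyl)benzoic acid | COC(=O)c1cc(OC)c(C(=O)O)c(OCc2ccccc2)c1OC | intermediate
11 | 3-methoxy-5-methylphenol | COc1cc(C)cc(O)c1 | starting material
12 | 3-methoxy-5-methylphenyl N-isopropylcarbamate | COc1cc(C)cc(OC(=O)NC(C)C)c1 | intermediate
13 | 3-methoxy-5-methylphenyl N-(tert-butyldimethylsilyl)-N-isopropylcarbamate | COc1cc(C)cc(OC(=O)N(C(C)C)[Si](C)(C)C(C)(C)C)c1 | intermediate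
14 | 2-lithio-3-methoxy-5-methylphenyl N-(tert-butyldimethylsilyl)-N-isopropylcarbamate | COc1cc(C)cc(OC(=O)N(C(C)C)[Si](C)(C)C(C)(C)C)c1[Li] | intermediate
15 | 3-methoxy-5-methyl-2-(trimethylsilyl)phenyl N-(tert-butyldimethylsilyl)-N-isopropylcarbamate | COc1cc(C)cc(OC(=O)N(C(C)C)[Si](C)(C)C(C)(C)C)c1[Si](C)(C)C | intermediate
16 | 3-methoxy-5-methyl-2-(trimethylsilyl)phenyl N-isopropylcarbamate | COc1cc(C)cc(OC(=O)NC(C)C)c1[Si](C)(C)C | intermediate
17 | 3-methoxy-5-methyl-2-(trimethylsilyl)phenol | COc1cc(C)cc(O)c1[Si](C)(C)C | intermediate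
18 | 3-methoxy-5-methyl-2-(trimethylsilyl)phenyl trifluoromethanesulfonate | COc1cc(C)cc(OS(=O)(=O)C(F)(F)F)c1[Si](C)(C)C | intermediate
19 | 3-methoxy-5-methylbenzyne (3-methoxy-5-methyl-1,2-didehydrobenzene) | COC1=CC(C)=CC#C1 | intermediate
20 | caesium 2-{[2-(benzyloxy)-3,6-dimethoxy-4-(methoxycarbonyl)benzoyl]oxy}-6-methoxy-4-methylbenzen-1-ide (carbanion on the carbon between the ester oxygen and OMe) | COC(=O)c1cc(OC)c(C(=O)Oc2cc(C)cc(OC)[c-]2)c(OCc2ccccc2)c1OC.[Cs+] | intermediate
21 | methyl 3-(benzyloxy)-4-(2-hydroxy-6-methoxy-4-methylbenzoyl)-2,5-dimethoxybenzoate | COC(=O)c1cc(OC)c(C(=O)c2c(O)cc(C)cc2OC)c(OCc2ccccc2)c1OC | intermediate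
22 | pseudocercone A, methyl 3-hydroxy-4-(2-hydroxy-6-methoxy-4-methylbenzoyl)-2,5-dimethoxybenzoate | COC(=O)c1cc(OC)c(C(=O)c2c(O)cc(C)cc2OC)c(O)c1OC | target

**Step count**
Total: 11 steps. Longest linear sequence: 8 steps (steps 1–6, 10, 11); the aryne precursor branch (steps 7–9) joins at step 10.

**Steps most likely to fail**

1. Step 10. Protonation of the aryl carbanion, or simple O-arylation without acyl shift, may outrun the hindered 1,3-acyl transfer onto a carbonyl flanked by OBn and OMe. The product phenoxide may also be arylated by further aryne. The fallback makes the same carbanion with no proton source, by halogen–magnesium exchange on a preformed aryl ester (anionic Fries rearrangement). It sets out from 16 and 10. Ipso-iododesilylation of 16 with ICl (CH2Cl2, −78 °C) should give 2-iodo-3-methoxy-5-methylphenyl N-isopropylcarbamate F1, and DBU/Et2NH in MeCN then frees 2-iodo-3-methoxy-5-methylphenol F2. Acid 10 is converted with oxalyl chloride and catalytic DMF into methyl 3-(benzyloxy)-4-(chlorocarbonyl)-2,5-dimethoxybenzoate F3, which is coupled with F2 (Et3N, DMAP, CH2Cl2) to 2-iodo-3-methoxy-5-methylphenyl 2-(benzyloxy)-3,6-dimethoxy-4-(methoxycarbonyl)benzoate F4. Treatment with i-PrMgCl·LiCl in THF at −40 °C exchanges the iodine faster than it attacks either ester, and on warming the arylmagnesium should shift the acyl group from O to C, coming back to the route at 21.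

2. Step 3. The C2 methoxy group is flanked on both sides and twisted out of conjugation, so hydride may migrate instead of aryl in the Criegee adduct, and the aldehyde would be over-oxidised to the carboxylic acid. The fallback sets out from 3, where the free ortho phenoxide guarantees aryl migration. Dakin oxidation of 3 with alkaline H2O2 at 0 °C should give methyl 2,3-dihydroxy-5-methoxybenzoate F5. The non-chelated C3–OH is benzylated selectively (BnBr 1 equiv, K2CO3, acetone, rt) to methyl 3-(benzyloxy)-2-hydroxy-5-methoxybenzoate F6. The chelated C2–OH is then methylated (MeI, K2CO3, DMF, 60 °C) to methyl 3-(benzyloxy)-2,5-dimethoxybenzoate F7, and hydrogenolysis (H2, Pd/C, EtOAc) comes back to the route at 6.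

3. Step 1. The phenoxide is deactivated and chelated by the ortho ester, so attack on formaldehyde may be slow and conversion incomplete. The fallback sets out from 1, replaces C–C by C–Br bond formation and bypasses steps 1–3. Bromination ortho to the phenol (NBS, MeCN, 0 °C) should give methyl 3-bromo-2-hydroxy-5-methoxybenzoate F8, and O-methylation (MeI, K2CO3, DMF) gives methyl 3-bromo-2,5-dimethoxybenzoate F9. Miyaura borylation (B2pin2, Pd(dppf)Cl2, KOAc, dioxane, 90 °C) gives methyl 2,5-dimethoxy-3-(4,4,5,5-tetramethyl-1,3,2-dioxaborolan-2-yl)benzoate F10, and oxidation of the C–B bond (NaBO3·4H2O, THF/H2O, rt) comes back to the route at 6.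

**Further compounds**
F1 | step 10 | 2-iodo-3-methoxy-5-methylphenyl N-isopropylcarbamate | COc1cc(C)cc(OC(=O)NC(C)C)c1I
F2 | step 10 | 2-iodo-3-methoxy-5-methylphenol | COc1cc(C)cc(O)c1I
F3 | step 10 | methyl 3-(benzyloxy)-4-(chlorocarbonyl)-2,5-dimethoxybenzoate | COC(=O)c1cc(OC)c(C(=O)Cl)c(OCc2ccccc2)c1OC
F4 | step 10 | 2-iodo-3-methoxy-5-methylphenyl 2-(benzyloxy)-3,6-dimethoxy-4-(methoxycarbonyl)benzoate | COC(=O)c1cc(OC)c(C(=O)Oc2cc(C)cc(OC)c2I)c(OCc2ccccc2)c1OC
F5 | step 3 | methyl 2,3-dihydroxy-5-methoxybenzoate | COC(=O)c1cc(OC)cc(O)c1O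
F6 | step 3 | methyl 3-(benzyloxy)-2-hydroxy-5-methoxybenzoate | COC(=O)c1cc(OC)cc(OCc2ccccc2)c1O
F7 | step 3 | methyl 3-(benzyloxy)-2,5-dimethoxybenzoate | COC(=O)c1cc(OC)cc(OCc2ccccc2)c1OC
F8 | step 1 | methyl 3-bromo-2-hydroxy-5-methoxybenzoate | COC(=O)c1cc(OC)cc(Br)c1O
F9 | step 1 | methyl 3-bromo-2,5-dimethoxybenzoate | COC(=O)c1cc(OC)cc(Br)c1OC
F10 | step 1 | methyl 2,5-dimethoxy-3-(4,4,5,5-tetramethyl-1,3,2-dioxaborolan-2-yl)benzoate | COC(=O)c1cc(OC)cc(B2OC(C)(C)C(C)(C)O2)c1OC
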